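With the quinone ring numbered C1(=O), C2(OMe), C3(H), C4(=O), C5(Me), C6(pentacosyl), the target is traced back to the phenol bearing OH on C4 and H on C1, and that benzene ring is cut into C2–C3 (methoxyethyne) and C4–C5–C6–C1 (a 3-alkyl-4-methylcyclobutenone). Heating the two partners joins C3–C4 and C1–C2, re-forms C4–C5 and aromatises, so the carbocycle and all four substituents are set in one operation. The feature exploited is the meta placement of the C2 and C4 oxygens on the six-membered ring, with C3 unsubstituted and C1 para to the new hydroxyl, open for the final oxidation. The precursor is racemic 4-methyl-3-pentacosylcyclobut-2-enone, built by a keteniminium–alkyne [2+2].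

Key step: step 5

Remark: the target has no stereocentre, so no enantiomer has to be selected; the one stereocentre on the route (C4 of the cyclobutenone) is made racemic and vanishes on aromatisation.

Step 1
Reactants: 1 1-hexacosanol
Product: 2 hexacosanal
Conditions: TEMPO (10 mol%), PhI(OAc)2 (1.1 equiv), CH2Cl2, 35 °C
Reagents that add atoms: none
Why: TEMPO-catalysed (oxoammonium) oxidation of a primary alcohol should stop at the aldehyde under anhydrous conditions, and gentle warming keeps the waxy C26 alcohol in solution.

Step 2
Reactants: 2 hexacosanal
Product: 3 heptacos-1-yne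
Conditions: dimethyl (1-diazo-2-oxopropyl)phosphonate (1.3 equiv), K2CO3 (2 equiv), MeOH/THF, rt
Reagents that add atoms: dimethyl (1-diazo-2-oxopropyl)phosphonate, CC(=O)C(=[N+]=[N-])P(=O)(OC)OC
Why: Ohira–Bestmann (Seyferth–Gilbert) homologation should convert an unhindered, saturated aliphatic aldehyde into the terminal alkyne with one added carbon under mild carbonate conditions.

Step 3
Reactants: 3 heptacos-1-yne; 4 N,N-dimethylpropanamide
Product: 7 4-methyl-3-pentacosylcyclobut-2-en-1-one (racemic), via keteniminium triflate 5 (not isolated), via cyclobuteniminium triflate 6 (not isolated)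
Conditions: 4 (1.5 equiv), Tf2O (1.6 equiv), 2,4,6-collidine (1.6 equiv), ClCH2CH2Cl, −15 °C → 80 °C; then H2O, 60 °C
Reagents that add atoms: water, O
Why: Ghosez keteniminium–alkyne [2+2] cycloaddition, in which the terminal alkyne carbon attacks the electrophilic central carbon of 5 and the internal carbon closes onto the methyl-bearing carbon, should fix the 3-alkyl-4-methyl pattern before hydrolysis of iminium 6 releases the ketone; C4 is formed racemic without control, which is acceptable because it is destroyed in step 5.

Step 4
Reactants: 8 2-chloro-1,1-dimethoxyethane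
Product: 11 methoxyethyne (toluene solution), via 1-chloro-2-methoxyethene 9 (not isolated), via sodium methoxyethynide 10 (not isolated)
Conditions: NaNH2 (3.1 equiv), liq. NH3, −33 °C; cold brine, −70 °C; distilled into toluene, −78 °C
Reagents that add atoms: none
Why: Twofold amide-induced β-elimination (methanol, then HCl), the standard laboratory preparation of this ynol ether, should give acetylide 10, which the aqueous quench protonates, and distilling the low-boiling product straight into cold toluene gives a stock solution that is never handled neat.

Step 5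
Reactants: 7 4-methyl-3-pentacosylcyclobut-2-en-1-one (racemic); 11 methoxyethyne
Product: 16 5-methoxy-2-methyl-3-pentacosylphenol, via vinylketene 12 (not isolated), via 4-vinylcyclobutenone 13 (not isolated), via dienylketene 14 (not isolated), via cyclohexa-2,4-dienone 15 (not isolated)
Conditions: 11 (3 equiv), toluene, sealed tube, 80 °C → 100 °C
Reagents that add atoms: none
Why: Thermal conrotatory 4π opening of 7 (methyl turning outward) gives vinylketene 12, whose ketene C=C adds to 11 in a [2+2] cycloaddition to give 13; a second 4π opening gives dienylketene 14, which cyclises to 15 and enolises to 16. The closest known reaction type is the Danheiser benzannulation of cyclobutenones with alkoxyalkynes, which delivers resorcinol monoethers. The six-membered carbocycle is closed by a thermal disrotatory 6π electrocyclisation of the (3E)-dienylketene, which joins the ketene carbon to the methyl-bearing diene terminus (C4–C5 of the target) after the [2+2] has made C3–C4 and C1–C2. No stereocentre persists: the racemic centre of 7 reappears in 15 and is erased by tautomerisation, for which the hydrogen on that carbon is required. The step needs regiocontrol in the ketene–ynol ether union, and the polarisation of 11 secures it, because its nucleophilic CH terminus bonds to the electrophilic ketene carbonyl carbon, placing OMe meta to OH and leaving the CH between C–OMe and C–pentacosyl as the only free para position. Release of ring strain in both cyclobutenone openings and the gain of aromaticity drive the cascade, and an excess of 11 in a closed vessel keeps the ynol ether available to trap 12.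

Step 6
Reactants: 16 5-methoxy-2-methyl-3-pentacosylphenol
Product: 17 2-methoxy-5-methyl-6-pentacosylcyclohexa-2,5-diene-1,4-dione (target)
Conditions: Fremy's salt (3 equiv), Aliquat 336 (10 mol%), CH2Cl2/aq. KH2PO4, rt
Reagents that add atoms: potassium nitrosodisulfonate (Fremy's salt), [K+].[K+].[O]N(S(=O)(=O)[O-])S(=O)(=O)[O-]
Why: Teuber oxidation with the nitrosodisulfonate radical should convert a phenol with a free para carbon into the p-quinone, here at the only para position (the CH between the methoxy- and pentacosyl-bearing carbons), while the phase-transfer salt carries the oxidant to the lipophilic substrate.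

Compound list
1 | 1-hexacosanol | CCCCCCCCCCCCCCCCCCCCCCCCCCO | starting material
2 | hexacosanal | CCCCCCCCCCCCCCCCCCCCCCCCCC=O | intermediate
3 | heptacos-1-yne | CCCCCCCCCCCCCCCCCCCCCCCCCC#C | intermediate
4 | N,N-dimethylpropanamide | CCC(=O)N(C)C | starting material
5 | N,N-dimethyl-N-(prop-1-en-1-ylidene)ammonium triflate (methylketeniminium triflate) | CC=C=[N+](C)C.[O-]S(=O)(=O)C(F)(F)F | intermediate (not isolated)
6 | N,N-dimethyl-(4-methyl-3-pentacosylcyclobut-2-en-1-ylidene)ammonium triflate (racemic) | CC1C(=[N+](C)C)C=C1CCCCCCCCCCCCCCCCCCCCCCCCC.[O-]S(=O)(=O)C(F)(F)F | intermediate (not isolated)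
7 | 4-methyl-3-pentacosylcyclobut-2-en-1-one (racemic) | CC1C(=O)C=C1CCCCCCCCCCCCCCCCCCCCCCCCC | intermediate
8 | 2-chloro-1,1-dimethoxyethane | COC(CCl)OC | starting material
9 | 1-chloro-2-methoxyethene (E/Z not defined) | COC=CCl | intermediate (not isolated)
10 | sodium methoxyethynide | [Na+].[C-]#COC | intermediate (not isolated)
11 | methoxyethyne | COC#C | intermediate
12 | (E)-3-pentacosylpenta-1,3-dien-1-one (vinylketene) | C/C=C(/C=C=O)CCCCCCCCCCCCCCCCCCCCCCCCC | intermediate (not isolated)
13 | 3-methoxy-4-[(E)-octacos-2-en-3-yl]cyclobut-2-en-1-one (racemic) | C/C=C(/C1C(=O)C=C1OC)CCCCCCCCCCCCCCCCCCCCCCCCC | intermediate (not isolated)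
14 | (3E,5E)-3-methoxy-5-pentacosylhepta-1,3,5-trien-1-one (dienylketene) | C/C=C(/C=C(\C=C=O)OC)CCCCCCCCCCCCCCCCCCCCCCCCC | intermediate (not isolated)
15 | 3-methoxy-6-methyl-5-pentacosylcyclohexa-2,4-dien-1-one (racemic) | CC1C(=O)C=C(OC)C=C1CCCCCCCCCCCCCCCCCCCCCCCCC | intermediate (not isolated)
16 | 5-methoxy-2-methyl-3-pentacosylphenol | COc1cc(O)c(C)c(CCCCCCCCCCCCCCCCCCCCCCCCC)c1 | intermediate
17 | 2-methoxy-5-methyl-6-pentacosylcyclohexa-2,5-diene-1,4-dione (achiral) | CCCCCCCCCCCCCCCCCCCCCCCCCC1=C(C)C(=O)C=C(OC)C1=O | target

Total step count: 6.
Longest linear sequence: 5 (steps 1, 2, 3, 5, 6); step 4 is a one-step side branch.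

Steps most likely to fail

Step 5. The low-boiling ynol ether may escape into the headspace or self-condense on heating before vinylketene 12 is formed, leaving 12 to dimerise or to acylate phenol already made. Any aryl ester from that acylation would be cleaved by brief K2CO3/MeOH treatment of the crude. The fallback sets out from 7 and uses commercial, higher-boiling ethoxyethyne (toluene, 80 °C, kept below the temperature at which it fragments to ketene) in the same benzannulation to give 5-ethoxy-2-methyl-3-pentacosylphenol F1. Teuber oxidation as in step 6 would give 2-ethoxy-5-methyl-6-pentacosylcyclohexa-2,5-diene-1,4-dione F2. Acid-catalysed alkoxy exchange of this vinylogous ester (MeOH/THF, cat. H2SO4, reflux) would then install the methyl ether, and the fallback comes back to the route at 17.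

Step 3. The α-unbranched keteniminium ion 5 may self-condense, or be captured by the pyridine base, faster than it adds to an unactivated and sparingly soluble alkyne. The fallback sets out from 3 and moves the C-methyl group to the end:
- Dichloroketene cycloaddition (Cl3CCOCl, Zn–Cu, Et2O/DME) should give 4,4-dichloro-3-pentacosylcyclobut-2-en-1-one F3.
- Reductive dechlorination (Zn, AcOH, TMEDA, EtOH) should give 3-pentacosylcyclobut-2-en-1-one F4.
- Benzannulation with 11 as in step 5 should give 3-methoxy-5-pentacosylphenol F5.
- Teuber oxidation as in step 6 should give 2-methoxy-6-pentacosylcyclohexa-2,5-diene-1,4-dione F6.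
- Silver-catalysed persulfate decarboxylation of acetic acid (AcOH, AgNO3, (NH4)2S2O8, MeCN/H2O/CH2Cl2, 65 °C) should then methylate C5. The methyl radical is expected to add at the open carbon of the alkyl-substituted enone and not at C3 beside the donor methoxy group.

This fallback comes back to the route at 17.

Step 6. Transfer of the water-borne radical oxidant to the waxy phenol may be slow, giving phenoxyl radicals time to couple at the open ortho carbon or to be over-oxidised. The fallback sets out from 16 and uses a homogeneous two-electron dearomatisation: PhI(OAc)2 (2.2 equiv) in MeOH/CH2Cl2 at 0 °C should give the p-quinone monoketal 4,4,5-trimethoxy-2-methyl-3-pentacosylcyclohexa-2,5-dien-1-one F7. Mild ketal hydrolysis (aq. AcOH/THF, rt) would unmask the second carbonyl, and the fallback comes back to the route at 17.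

Further compounds
F1 | step 5 | 5-ethoxy-2-methyl-3-pentacosylphenol | CCOc1cc(O)c(C)c(CCCCCCCCCCCCCCCCCCCCCCCCC)c1
F2 | step 5 | 2-ethoxy-5-methyl-6-pentacosylcyclohexa-2,5-diene-1,4-dione | CCCCCCCCCCCCCCCCCCCCCCCCCC1=C(C)C(=O)C=C(OCC)C1=O
F3 | step 3 | 4,4-dichloro-3-pentacosylcyclobut-2-en-1-one | O=C1C=C(CCCCCCCCCCCCCCCCCCCCCCCCC)C1(Cl)Cl
F4 | step 3 | 3-pentacosylcyclobut-2-en-1-one | O=C1C=C(CCCCCCCCCCCCCCCCCCCCCCCCC)C1
F5 | step 3 | 3-methoxy-5-pentacosylphenol | COc1cc(O)cc(CCCCCCCCCCCCCCCCCCCCCCCCC)c1
F6 | step 3 | 2-methoxy-6-pentacosylcyclohexa-2,5-diene-1,4-dione | COC1=CC(=O)C=C(CCCCCCCCCCCCCCCCCCCCCCCCC)C1=O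
F7 | step 6 | 4,4,5-trimethoxy-2-methyl-3-pentacosylcyclohexa-2,5-dien-1-one | COC1=CC(=O)C(C)=C(CCCCCCCCCCCCCCCCCCCCCCCCC)C1(OC)OC
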